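Two questions stand on this flask, and two earlier runs have to answer them.

| flask | starting material | second substrate | gas | free catalyst | remark | time |
|---|---|---|---|---|---|---|
| delta | 0.052 M | 0.036 M | 21 mM (held) | 99 µM | run made earlier |  |
| epsilon | 0.052 M | 0.057 M | 21 mM (held) | 99 µM | run made earlier |  |
| flask | 0.052 M | 0.0260 M | 21 mM (held) | 99 µM |  | 10 min |

| run | time / min | target / % |
|---|---|---|
| delta | 1.00 | 0.5 |
| delta | 1.50 | 1.5 |
| delta | 2.50 | 3.4 |
| delta | 4.00 | 6.7 |
| delta | 8.00 | 19.1 |
| delta | 12.0 | 31.5 |
| epsilon | 1.00 | 0 |
| epsilon | 1.50 | 0.7 |
| epsilon | 2.50 | 2.4 |
| epsilon | 4.00 | 6.2 |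
| epsilon | 8.00 | 18.2 |
| epsilon | 12.0 | 29.7 |

(readings scatter by 0.5 percentage points)

1. amount of target at 10 min, in percent of the starting material charged
2. amount of target if the flask were left three thousand times as long, in percent of the starting material charged

- at the start none of the gas is in solution

Between its fourth and last readings the delta run climbs at 1.61 mM min⁻¹, and that line, extended back, meets zero at a dead time of 1.84 min. I carry one quantity, the working rate (turnover frequency): target made per minute on the straight stretch, divided by the free catalyst charged, here 16.3 min⁻¹. The epsilon run reads 15.4 min⁻¹.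

Two extreme versions of the flask can be reckoned. In the first, second substrate is the limiting reagent, one going per target, and the working rate follows its charge: that gives 18.3% at the asked time and a ceiling of 50.0%. In the second, the rate ignores second substrate and target takes none of it: that gives 25.3% and a ceiling of 100%.

The ratio of the two working rates, in which time drops out, is the reading I can hold against them. Epsilon over delta it reads 0.945, less than their charge ratio of second substrate, 1.58, so I commit to the second version. Two doubts remain: this flask's charge of second substrate is lower than in both earlier runs, and these readings give a rate of target, not what each target consumes.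

The forecast says 25.3% and 50%, “Assuming 1:1 stoichiometry, which the data do not prove”. The flask gives 26.0% and 100%.

    starting material + free catalyst ⇌ catalyst intermediate A (K = 28.0 M⁻¹, k = 45.0 M⁻¹ s⁻¹)
    partner + catalyst intermediate A → free catalyst + target (k = 46.0 M⁻¹ s⁻¹)
    second substrate + free catalyst ⇌ catalyst intermediate B (K = 760 M⁻¹, k = 71.0 M⁻¹ s⁻¹)
    partner + catalyst intermediate B → free catalyst + second product (k = 5100 M⁻¹ s⁻¹)
    2 second substrate → self-condensation product (k = 0.340 M⁻¹ s⁻¹)
    gas ⇌ partner, rate k6*(csat - [partner]) (kL = 0.00650 s⁻¹)
    catalyst intermediate B → spent catalyst (k = 0.0190 s⁻¹)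

This flask has not come to rest. At 10.0 min it still holds 74% of its starting material, which at the working rate read from the delta run comes to an estimated 23.8 min more. At 100 min target stands at 99.9%, starting material at 0.0656%, and free catalyst has risen from 51.3% to 89.2%, while spent catalyst reads 10.6% and then 10.7%.

For the neighbour flask charged with 5.9 × 10⁻⁵ M of free catalyst, the same working rate and dead time give 15.1%. That flask gives 17.7%.

The earlier runs and the new flask are calculated from invented constants.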